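**Retrosynthetic overview**
1. The target comes from its 13‑desacetyl 8,13‑diol by selective acetylation; the exo‑methylene (C15=C17) is added late by Eschenmoser methylenation of the macrocyclic lactone.
2. The 14‑membered carbocycle (formed last of the three rings) is closed by ring‑closing metathesis at C6=C7; the epoxide (second ring) is set just before by a matched Sharpless epoxidation of the 13S allylic alcohol.
3. The C13–C14 bond comes from a Fukuyama ketone synthesis (alkylzinc of an east lactone iodide plus a west enoyl thioester), followed by CBS reduction of the enone.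
4. West fragment: geraniol, catalytic Sharpless epoxidation (first stereocentre, C8), reductive opening to (R)‑linalool, SeO2 oxidation to the C13 acid level.
5. East fragment: pent‑1‑en‑4‑yne, carboalumination/carboxylation, β‑keto ester, ketoreductase reduction (C2), Fráter–Seebach anti‑alkylation (C1), then the cis γ‑lactone (first ring).

Assumption: locants follow cembrane numbering (C1 lactone β‑CH, C2 lactone O–CH, C3=C4, C6=C7, C8 carbinol, C11/C12 epoxide, C13 acetoxy carbon, C14 CH2, C15 α‑carbon, C16 lactone C=O, C17 exo‑CH2); the target SMILES then reads (1S,2S,3E,6E,8R,11S,12R,13S).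

**West fragment**

Step 1
Reactants: 1 geraniol
Product: 2 (2R,3R)-2,3-epoxygeraniol
Conditions: Ti(OiPr)4 (5 mol%), D-(−)-diisopropyl tartrate (6 mol%), t-BuOOH (anhydrous), 4 Å molecular sieves, CH2Cl2, −20 °C
Reagents that add atoms: tert-butyl hydroperoxide, CC(C)(C)OO
Why: Catalytic Sharpless asymmetric epoxidation; the titanium/D‑tartrate complex delivers oxygen to one face of the allylic alcohol and sets the (2R,3R) epoxide, whose C3 becomes C8 of the target.

Step 2
Reactants: 2 (2R,3R)-2,3-epoxygeraniol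
Product: 3 (2S,3R)-2-(iodomethyl)-3-methyl-3-(4-methylpent-3-en-1-yl)oxirane
Conditions: PPh3, I2, imidazole, CH2Cl2, 0 °C
Reagents that add atoms: iodine, II
Why: Appel‑type iodination of the primary alcohol (SN2 at CH2) leaves the epoxide and its stereocentres untouched.

Step 3
Reactants: 3 (2S,3R)-2-(iodomethyl)-3-methyl-3-(4-methylpent-3-en-1-yl)oxirane
Product: 4 (R)-linalool
Conditions: Zn dust, AcOH, EtOH, 0 °C to rt
Reagents that add atoms: none
Why: Zinc‑mediated reductive β‑elimination of the β‑iodo epoxide gives the transposed tertiary allylic alcohol; the C–O bond at the tertiary centre is not broken, so its configuration is kept.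

Step 4
Reactants: 4 (R)-linalool
Product: 5 triethyl{[(3R)-3,7-dimethylocta-1,6-dien-3-yl]oxy}silane
Conditions: Et3SiOTf, 2,6-lutidine, CH2Cl2, −78 to 0 °C
Reagents that add atoms: triethylsilyl triflate, CC[Si](CC)(CC)OS(=O)(=O)C(F)(F)F
Why: Silyl triflate silylation of the hindered tertiary alcohol masks O8, which would otherwise cyclise onto the later enone or epoxide.

Step 5
Reactants: 5 triethyl{[(3R)-3,7-dimethylocta-1,6-dien-3-yl]oxy}silane
Product: 6 (2E,6R)-2,6-dimethyl-6-(triethylsilyloxy)octa-2,7-dien-1-ol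
Conditions: SeO2 (0.3 equiv), t-BuOOH (3 equiv), CH2Cl2, 0 °C to rt
Reagents that add atoms: tert-butyl hydroperoxide, CC(C)(C)OO
Why: Sharpless–Umbreit allylic oxidation (ene reaction then [2,3] shift) oxidises only the E‑methyl of the trisubstituted alkene; any over‑oxidised aldehyde 7 is carried into step 6.

Step 6
Reactants: 6 (2E,6R)-2,6-dimethyl-6-(triethylsilyloxy)octa-2,7-dien-1-ol
Product: 7 (2E,6R)-2,6-dimethyl-6-(triethylsilyloxy)octa-2,7-dienal
Conditions: MnO2 (activated, excess), CH2Cl2, rt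
Reagents that add atoms: none
Why: Allylic oxidation with MnO2 is neutral and selective for the allylic primary alcohol, with no E/Z erosion.

Step 7
Reactants: 7 (2E,6R)-2,6-dimethyl-6-(triethylsilyloxy)octa-2,7-dienal
Product: 8 (2E,6R)-2,6-dimethyl-6-(triethylsilyloxy)octa-2,7-dienoic acid
Conditions: NaClO2, NaH2PO4, 2-methylbut-2-ene, t-BuOH/H2O, 0 °C to rt
Reagents that add atoms: sodium chlorite, [Na+].[O-]Cl=O
Why: Pinnick oxidation converts the enal to the acid without touching the alkenes (hypochlorite is scavenged) or the silyl ether.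

Step 8
Reactants: 8 (2E,6R)-2,6-dimethyl-6-(triethylsilyloxy)octa-2,7-dienoic acid
Product: 9 S-ethyl (2E,6R)-2,6-dimethyl-6-(triethylsilyloxy)octa-2,7-dienethioate
Conditions: EtSH, EDC·HCl, DMAP (10 mol%), CH2Cl2, 0 °C to rt
Reagents that add atoms: ethanethiol, CCS
Why: Steglich‑type carbodiimide thioesterification gives the acyl donor for the Fukuyama coupling; the α‑methyl enoate is a poor Michael acceptor for the thiol.

**East fragment**

Step 9
Reactants: 10 pent-1-en-4-yne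
Product: 13 (2E)-3-methylhexa-2,5-dienoic acid, via alkenylalane 11 (not isolated), via lithium alanate 12 (not isolated)
Conditions: Me3Al (2 equiv), Cp2ZrCl2 (25 mol%), CH2Cl2, 0 °C to rt; then n-BuLi, THF, −78 °C; CO2, −78 °C to rt; aq. HCl
Reagents that add atoms: trimethylaluminium, C[Al](C)C; carbon dioxide, O=C=O
Why: Negishi zirconium‑catalysed carboalumination adds Me–Al syn across the alkyne (fixing the E trisubstituted alkene, the isolated alkene reacts far more slowly), and the ate complex is carboxylated with retention.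

Step 10
Reactants: 13 (2E)-3-methylhexa-2,5-dienoic acid; 14 potassium ethyl malonate
Product: 16 ethyl (4E)-5-methyl-3-oxoocta-4,7-dienoate, via acyl imidazolide 15 (not isolated)
Conditions: 1,1'-carbonyldiimidazole, THF, rt; then 14, MgCl2, Et3N, THF, rt to 45 °C; aq. citric acid
Reagents that add atoms: none
Why: Masamune–Brooks C‑acylation of the magnesium malonate by the acyl imidazolide followed by decarboxylation builds the β‑keto ester under near‑neutral conditions that do not move the skipped diene into conjugation.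

Step 11
Reactants: 16 ethyl (4E)-5-methyl-3-oxoocta-4,7-dienoate
Product: 17 ethyl (3R,4E)-3-hydroxy-5-methylocta-4,7-dienoate
Conditions: ketoreductase (NADPH-dependent, R-selective, chosen from a screening panel), NADP+ (cat.), iPrOH (10 vol%), KH2PO4/K2HPO4 buffer pH 7.0, 30 °C
Reagents that add atoms: none
Why: Enzymatic carbonyl reduction by a ketoreductase delivers hydride to one face of the β‑keto ester (a classic substrate class) and sets C2 as the 3R alcohol, leaving all C=C bonds untouched.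

Step 12
Reactants: 17 ethyl (3R,4E)-3-hydroxy-5-methylocta-4,7-dienoate; 18 tert-butyl bromoacetate
Product: 20 4-tert-butyl 1-ethyl (2S)-2-[(1S,2E)-1-hydroxy-3-methylhexa-2,5-dien-1-yl]butanedioate, via dilithium dianion 19 (not isolated)
Conditions: LiN(iPr)2 (2.2 equiv), THF, −78 to −20 °C; then 18, DMPU, −78 to −30 °C
Reagents that add atoms: none
Why: Fráter–Seebach alkylation; the lithium‑chelated alkoxide–enolate is alkylated on the face away from the carbinol substituent, giving the anti product that maps onto the cis lactone (C1 set from C2).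

Step 13
Reactants: 20 4-tert-butyl 1-ethyl (2S)-2-[(1S,2E)-1-hydroxy-3-methylhexa-2,5-dien-1-yl]butanedioate
Product: 21 tert-butyl (3R,4S,5E)-4-hydroxy-3-(hydroxymethyl)-6-methylnona-5,8-dienoate
Conditions: LiBH4, MeOH (1 equiv), THF, 0 °C
Reagents that add atoms: none
Why: Chemoselective borohydride reduction; the hydroxyl‑activated ethyl ester is reduced while the tert‑butyl ester is inert.

Step 14
Reactants: 21 tert-butyl (3R,4S,5E)-4-hydroxy-3-(hydroxymethyl)-6-methylnona-5,8-dienoate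
Product: 22 tert-butyl (3R,4S,5E)-4-hydroxy-6-methyl-3-[(tosyloxy)methyl]nona-5,8-dienoate
Conditions: TsCl (1.05 equiv), Et3N, Me3N·HCl (cat.), CH2Cl2, −10 °C
Reagents that add atoms: 4-toluenesulfonyl chloride, Cc1ccc(cc1)S(Cl)(=O)=O
Why: Selective sulfonylation of the primary over the secondary allylic hydroxyl blocks C14–O, so only O2 can lactonise in the next step.

Step 15
Reactants: 22 tert-butyl (3R,4S,5E)-4-hydroxy-6-methyl-3-[(tosyloxy)methyl]nona-5,8-dienoate
Product: 25 [(2S,3R)-2-[(1E)-2-methylpenta-1,4-dien-1-yl]-5-oxooxolan-3-yl]methyl 4-methylbenzenesulfonate, via bis(trimethylsilyl) derivative 23 (not isolated), via hydroxy acid 24 (not isolated)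
Conditions: Me3SiOTf, 2,6-lutidine, CH2Cl2, 0 °C; then 10% aq. citric acid, THF, rt
Reagents that add atoms: none
Why: Buffered silyl‑triflate cleavage of the tert‑butyl ester (no free protic acid, so the allylic carbinol does not ionise) and spontaneous γ‑lactonisation of the hydroxy acid give the cis‑β,γ‑disubstituted lactone with both centres unchanged.

Step 16
Reactants: 25 [(2S,3R)-2-[(1E)-2-methylpenta-1,4-dien-1-yl]-5-oxooxolan-3-yl]methyl 4-methylbenzenesulfonate
Product: 26 (4S,5S)-4-(iodomethyl)-5-[(1E)-2-methylpenta-1,4-dien-1-yl]oxolan-2-one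
Conditions: NaI, NaHCO3, acetone, 50 °C
Reagents that add atoms: sodium iodide, [Na+].[I-]
Why: Finkelstein SN2 displacement at the primary carbon; no free hydroxymethyl lactone is ever formed, so translactonisation is avoided.

**Coupling and endgame**

Step 17
Reactants: 26 (4S,5S)-4-(iodomethyl)-5-[(1E)-2-methylpenta-1,4-dien-1-yl]oxolan-2-one; 9 S-ethyl (2E,6R)-2,6-dimethyl-6-(triethylsilyloxy)octa-2,7-dienethioate
Product: 28 (4S,5R)-4-[(3E,7R)-3,7-dimethyl-2-oxo-7-(triethylsilyloxy)nona-3,8-dien-1-yl]-5-[(1E)-2-methylpenta-1,4-dien-1-yl]oxolan-2-one, via alkylzinc iodide 27 (not isolated)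
Conditions: Zn dust (activated with Me3SiCl and 1,2-dibromoethane), THF/N,N-dimethylacetamide, 40 °C; then 9, PdCl2(PPh3)2 (10 mol%), toluene, rt
Reagents that add atoms: none
Why: Fukuyama coupling; the alkylzinc iodide tolerates the lactone and transfers to the acyl–palladium species from the thioester, giving the enone without over‑addition and with the E‑alkene intact.

Step 18
Reactants: 28 (4S,5R)-4-[(3E,7R)-3,7-dimethyl-2-oxo-7-(triethylsilyloxy)nona-3,8-dien-1-yl]-5-[(1E)-2-methylpenta-1,4-dien-1-yl]oxolan-2-one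
Product: 29 (4S,5R)-4-[(2S,3E,7R)-2-hydroxy-3,7-dimethyl-7-(triethylsilyloxy)nona-3,8-dien-1-yl]-5-[(1E)-2-methylpenta-1,4-dien-1-yl]oxolan-2-one
Conditions: (R)-2-methyl-CBS-oxazaborolidine [(3aR)-1-methyl-3,3-diphenyltetrahydro-1H,3H-pyrrolo[1,2-c][1,3,2]oxazaborole] (0.5 equiv), catecholborane, toluene, −78 °C
Reagents that add atoms: none
Why: Corey–Bakshi–Shibata reduction; the α‑methylalkenyl group acts as the large substituent, so the R catalyst gives the 13S allylic alcohol under reagent control, and catecholborane at −78 °C spares the lactone and the alkenes.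

Step 19
Reactants: 29 (4S,5R)-4-[(2S,3E,7R)-2-hydroxy-3,7-dimethyl-7-(triethylsilyloxy)nona-3,8-dien-1-yl]-5-[(1E)-2-methylpenta-1,4-dien-1-yl]oxolan-2-one
Product: 30 (4S,5R)-4-[(2S)-2-hydroxy-2-{(2S,3S)-2-methyl-3-[(3R)-3-methyl-3-(triethylsilyloxy)pent-4-en-1-yl]oxiran-2-yl}ethyl]-5-[(1E)-2-methylpenta-1,4-dien-1-yl]oxolan-2-one
Conditions: Ti(OiPr)4 (1.2 equiv), L-(+)-diisopropyl tartrate (1.5 equiv), t-BuOOH (anhydrous), 4 Å molecular sieves, CH2Cl2, −20 °C; aq. tartaric acid work-up (no base)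
Reagents that add atoms: tert-butyl hydroperoxide, CC(C)(C)OO
Why: Sharpless epoxidation of a secondary allylic alcohol in the matched sense (L‑tartrate with the 13S carbinol) gives the erythro 11S,12R epoxide (the oxirane C12 descriptor reads S while O13 is free), touches no other alkene, and leaves any 13R epimer largely unreacted.

Step 20
Reactants: 30 (4S,5R)-4-[(2S)-2-hydroxy-2-{(2S,3S)-2-methyl-3-[(3R)-3-methyl-3-(triethylsilyloxy)pent-4-en-1-yl]oxiran-2-yl}ethyl]-5-[(1E)-2-methylpenta-1,4-dien-1-yl]oxolan-2-one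
Product: 31 (4S,5R)-4-[(2S)-2-{(2R,3S)-2-methyl-3-[(3R)-3-methyl-3-(triethylsilyloxy)pent-4-en-1-yl]oxiran-2-yl}-2-(triethylsilyloxy)ethyl]-5-[(1E)-2-methylpenta-1,4-dien-1-yl]oxolan-2-one
Conditions: Et3SiCl, imidazole, DMAP (cat.), DMF, 0 °C to rt
Reagents that add atoms: chlorotriethylsilane, CC[Si](Cl)(CC)CC
Why: Silyl ether protection of O13 under basic, non‑Lewis‑acidic conditions prevents Payne rearrangement and translactonisation during the later enolate chemistry.

Step 21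
Reactants: 31 (4S,5R)-4-[(2S)-2-{(2R,3S)-2-methyl-3-[(3R)-3-methyl-3-(triethylsilyloxy)pent-4-en-1-yl]oxiran-2-yl}-2-(triethylsilyloxy)ethyl]-5-[(1E)-2-methylpenta-1,4-dien-1-yl]oxolan-2-one
Product: 32 (1S,2R,3E,6E,8R,11S,12R,13S)-11,12-epoxy-8,13-bis(triethylsilyloxy)-17-norcembra-3,6-dien-16,2-olide
Conditions: second-generation Grubbs catalyst (10 mol%), 1,4-benzoquinone (20 mol%), toluene (1 mM), 80 °C
Reagents that add atoms: none
Why: Ring‑closing metathesis of the two monosubstituted alkenes closes the 14‑membered ring; the fully substituted C8 next to the new alkene enforces E geometry, and benzoquinone suppresses isomerisation of the skipped diene.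

Step 22
Reactants: 32 (1S,2R,3E,6E,8R,11S,12R,13S)-11,12-epoxy-8,13-bis(triethylsilyloxy)-17-norcembra-3,6-dien-16,2-olide
Product: 34 (1S,2R,3E,6E,8R,11S,12R,13S)-17-(dimethylamino)-11,12-epoxy-8,13-bis(triethylsilyloxy)cembra-3,6-dien-16,2-olide (C15 epimer mixture), via lithium enolate 33 (not isolated)
Conditions: LiN(iPr)2 (1.3 equiv), THF, −78 °C; then CH2=NMe2+ I−, −78 °C to rt
Reagents that add atoms: dimethyl(methylidene)ammonium iodide, C=[N+](C)C.[I-]
Why: Mannich aminomethylation of the lactone enolate with Eschenmoser's salt; C15 is the only enolisable position and its new stereocentre is erased in the next step.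

Step 23
Reactants: 34 (1S,2R,3E,6E,8R,11S,12R,13S)-17-(dimethylamino)-11,12-epoxy-8,13-bis(triethylsilyloxy)cembra-3,6-dien-16,2-olide
Product: 36 (1S,2S,3E,6E,8R,11S,12R,13S)-11,12-epoxy-8,13-bis(triethylsilyloxy)cembra-3,6,15(17)-trien-16,2-olide, via trimethylammonium iodide 35 (not isolated)
Conditions: MeI (excess), THF, rt; then aq. NaHCO3, EtOAc, rt
Reagents that add atoms: none
Why: N‑methylation followed by mild base‑induced β‑elimination (Hofmann‑type, E1cB) of trimethylamine gives the exo‑methylene lactone without touching the epoxide.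

Step 24
Reactants: 36 (1S,2S,3E,6E,8R,11S,12R,13S)-11,12-epoxy-8,13-bis(triethylsilyloxy)cembra-3,6,15(17)-trien-16,2-olide
Product: 37 (1S,2S,3E,6E,8R,11S,12S,13S)-11,12-epoxy-8,13-dihydroxycembra-3,6,15(17)-trien-16,2-olide
Conditions: HF·pyridine, pyridine (excess), THF, 0 °C to rt
Reagents that add atoms: none
Why: Buffered fluoride desilylation removes both triethylsilyl ethers without generating alkoxides (no oxa‑Michael addition to the methylene lactone) and without strong acid (no epoxide opening by O8).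

Step 25
Reactants: 37 (1S,2S,3E,6E,8R,11S,12S,13S)-11,12-epoxy-8,13-dihydroxycembra-3,6,15(17)-trien-16,2-olide
Product: 38 (1S,2S,3E,6E,8R,11S,12R,13S)-13-acetoxy-11,12-epoxy-8-hydroxycembra-3,6,15(17)-trien-16,2-olide (CNP0288879.3)
Conditions: Ac2O (1.5 equiv), pyridine, DMAP (5 mol%), CH2Cl2, 0 °C
Reagents that add atoms: acetic anhydride, CC(=O)OC(C)=O
Why: Nucleophile‑catalysed acylation is selective for the secondary C13 hydroxyl over the hindered tertiary C8 hydroxyl.

**Compound list**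

1 | geraniol, (2E)-3,7-dimethylocta-2,6-dien-1-ol | OC/C=C(\C)CCC=C(C)C | starting material
2 | (2R,3R)-2,3-epoxygeraniol, [(2R,3R)-3-methyl-3-(4-methylpent-3-en-1-yl)oxiran-2-yl]methanol | OC[C@H]1O[C@]1(C)CCC=C(C)C | intermediate
3 | (2S,3R)-2-(iodomethyl)-3-methyl-3-(4-methylpent-3-en-1-yl)oxirane | IC[C@H]1O[C@]1(C)CCC=C(C)C | intermediate
4 | (R)-linalool, (3R)-3,7-dimethylocta-1,6-dien-3-ol | C=C[C@](C)(O)CCC=C(C)C | intermediate
5 | triethyl{[(3R)-3,7-dimethylocta-1,6-dien-3-yl]oxy}silane | C=C[C@](C)(O[Si](CC)(CC)CC)CCC=C(C)C | intermediate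
6 | (2E,6R)-2,6-dimethyl-6-(triethylsilyloxy)octa-2,7-dien-1-ol | C=C[C@](C)(O[Si](CC)(CC)CC)CC/C=C(\C)CO | intermediate
7 | (2E,6R)-2,6-dimethyl-6-(triethylsilyloxy)octa-2,7-dienal | C=C[C@](C)(O[Si](CC)(CC)CC)CC/C=C(\C)C=O | intermediate
8 | (2E,6R)-2,6-dimethyl-6-(triethylsilyloxy)octa-2,7-dienoic acid | C=C[C@](C)(O[Si](CC)(CC)CC)CC/C=C(\C)C(O)=O | intermediate
9 | S-ethyl (2E,6R)-2,6-dimethyl-6-(triethylsilyloxy)octa-2,7-dienethioate | C=C[C@](C)(O[Si](CC)(CC)CC)CC/C=C(\C)C(=O)SCC | intermediate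
10 | pent-1-en-4-yne | C=CCC#C | starting material
11 | dimethyl[(1E)-2-methylpenta-1,4-dien-1-yl]alumane | C=CC/C(C)=C/[Al](C)C | intermediate
12 | lithium butyl(dimethyl)[(1E)-2-methylpenta-1,4-dien-1-yl]aluminate | [Li+].C=CC/C(C)=C/[Al-](C)(C)CCCC | intermediate
13 | (2E)-3-methylhexa-2,5-dienoic acid | C=CC/C(C)=C/C(O)=O | intermediate
14 | potassium ethyl malonate | [K+].[O-]C(=O)CC(=O)OCC | starting material
15 | (2E)-1-(1H-imidazol-1-yl)-3-methylhexa-2,5-dien-1-one | C=CC/C(C)=C/C(=O)n1ccnc1 | intermediate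
16 | ethyl (4E)-5-methyl-3-oxoocta-4,7-dienoate | C=CC/C(C)=C/C(=O)CC(=O)OCC | intermediate
17 | ethyl (3R,4E)-3-hydroxy-5-methylocta-4,7-dienoate | C=CC/C(C)=C/[C@H](O)CC(=O)OCC | intermediate
18 | tert-butyl bromoacetate | BrCC(=O)OC(C)(C)C | starting material
19 | dilithium alkoxide–enolate (dianion) of 17 | [Li+].[Li+].C=CC/C(C)=C/[C@H]([O-])C=C([O-])OCC | intermediate
20 | 4-tert-butyl 1-ethyl (2S)-2-[(1S,2E)-1-hydroxy-3-methylhexa-2,5-dien-1-yl]butanedioate | C=CC/C(C)=C/[C@H](O)[C@H](CC(=O)OC(C)(C)C)C(=O)OCC | intermediate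
21 | tert-butyl (3R,4S,5E)-4-hydroxy-3-(hydroxymethyl)-6-methylnona-5,8-dienoate | C=CC/C(C)=C/[C@H](O)[C@H](CC(=O)OC(C)(C)C)CO | intermediate
22 | tert-butyl (3R,4S,5E)-4-hydroxy-6-methyl-3-[(tosyloxy)methyl]nona-5,8-dienoate | C=CC/C(C)=C/[C@H](O)[C@H](CC(=O)OC(C)(C)C)COS(=O)(=O)c1ccc(C)cc1 | intermediate
23 | trimethylsilyl (3R,4S,5E)-6-methyl-3-[(tosyloxy)methyl]-4-(trimethylsilyloxy)nona-5,8-dienoate | C=CC/C(C)=C/[C@H](O[Si](C)(C)C)[C@H](CC(=O)O[Si](C)(C)C)COS(=O)(=O)c1ccc(C)cc1 | intermediate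
24 | (3R,4S,5E)-4-hydroxy-6-methyl-3-[(tosyloxy)methyl]nona-5,8-dienoic acid | C=CC/C(C)=C/[C@H](O)[C@H](CC(O)=O)COS(=O)(=O)c1ccc(C)cc1 | intermediate
25 | [(2S,3R)-2-[(1E)-2-methylpenta-1,4-dien-1-yl]-5-oxooxolan-3-yl]methyl 4-methylbenzenesulfonate (cis lactone) | O=C1C[C@H](COS(=O)(=O)c2ccc(C)cc2)[C@H](/C=C(\C)CC=C)O1 | intermediate
26 | (4S,5S)-4-(iodomethyl)-5-[(1E)-2-methylpenta-1,4-dien-1-yl]oxolan-2-one (cis lactone) | O=C1C[C@H](CI)[C@H](/C=C(\C)CC=C)O1 | intermediate
27 | iodo{[(2S,3S)-2-[(1E)-2-methylpenta-1,4-dien-1-yl]-5-oxooxolan-3-yl]methyl}zinc | O=C1C[C@H](C[Zn]I)[C@H](/C=C(\C)CC=C)O1 | intermediate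
28 | (4S,5R)-4-[(3E,7R)-3,7-dimethyl-2-oxo-7-(triethylsilyloxy)nona-3,8-dien-1-yl]-5-[(1E)-2-methylpenta-1,4-dien-1-yl]oxolan-2-one | C=C[C@](C)(O[Si](CC)(CC)CC)CC/C=C(\C)C(=O)C[C@H]1CC(=O)O[C@H]1/C=C(\C)CC=C | intermediate
29 | (4S,5R)-4-[(2S,3E,7R)-2-hydroxy-3,7-dimethyl-7-(triethylsilyloxy)nona-3,8-dien-1-yl]-5-[(1E)-2-methylpenta-1,4-dien-1-yl]oxolan-2-one | C=C[C@](C)(O[Si](CC)(CC)CC)CC/C=C(\C)[C@@H](O)C[C@H]1CC(=O)O[C@H]1/C=C(\C)CC=C | intermediate
30 | (4S,5R)-4-[(2S)-2-hydroxy-2-{(2S,3S)-2-methyl-3-[(3R)-3-methyl-3-(triethylsilyloxy)pent-4-en-1-yl]oxiran-2-yl}ethyl]-5-[(1E)-2-methylpenta-1,4-dien-1-yl]oxolan-2-one | C=C[C@](C)(O[Si](CC)(CC)CC)CC[C@@H]1O[C@@]1(C)[C@@H](O)C[C@H]2CC(=O)O[C@H]2/C=C(\C)CC=C | intermediate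
31 | (4S,5R)-4-[(2S)-2-{(2R,3S)-2-methyl-3-[(3R)-3-methyl-3-(triethylsilyloxy)pent-4-en-1-yl]oxiran-2-yl}-2-(triethylsilyloxy)ethyl]-5-[(1E)-2-methylpenta-1,4-dien-1-yl]oxolan-2-one | C=C[C@](C)(O[Si](CC)(CC)CC)CC[C@@H]1O[C@@]1(C)[C@@H](O[Si](CC)(CC)CC)C[C@H]2CC(=O)O[C@H]2/C=C(\C)CC=C | intermediate
32 | (1S,2R,3E,6E,8R,11S,12R,13S)-11,12-epoxy-8,13-bis(triethylsilyloxy)-17-norcembra-3,6-dien-16,2-olide (14-membered ring, cis lactone, C15 is CH2) | C1C(=O)O[C@H]2/C=C(\C)C/C=C/[C@](C)(O[Si](CC)(CC)CC)CC[C@@H]3O[C@@]3(C)[C@@H](O[Si](CC)(CC)CC)C[C@@H]12 | intermediate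
33 | lithium enolate of 32 (C15=C16–OLi) | C1=C([O-])O[C@H]2/C=C(\C)C/C=C/[C@](C)(O[Si](CC)(CC)CC)CC[C@@H]3O[C@@]3(C)[C@@H](O[Si](CC)(CC)CC)C[C@@H]12.[Li+] | intermediate
34 | (1S,2R,3E,6E,8R,11S,12R,13S)-17-(dimethylamino)-11,12-epoxy-8,13-bis(triethylsilyloxy)cembra-3,6-dien-16,2-olide (C15 epimer mixture) | CN(C)CC1C(=O)O[C@H]2/C=C(\C)C/C=C/[C@](C)(O[Si](CC)(CC)CC)CC[C@@H]3O[C@@]3(C)[C@@H](O[Si](CC)(CC)CC)C[C@@H]12 | intermediate
35 | N,N,N-trimethylammonium iodide of 34 | C[N+](C)(C)CC1C(=O)O[C@H]2/C=C(\C)C/C=C/[C@](C)(O[Si](CC)(CC)CC)CC[C@@H]3O[C@@]3(C)[C@@H](O[Si](CC)(CC)CC)C[C@@H]12.[I-] | intermediate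
36 | (1S,2S,3E,6E,8R,11S,12R,13S)-11,12-epoxy-8,13-bis(triethylsilyloxy)cembra-3,6,15(17)-trien-16,2-olide | C=C1C(=O)O[C@H]2/C=C(\C)C/C=C/[C@](C)(O[Si](CC)(CC)CC)CC[C@@H]3O[C@@]3(C)[C@@H](O[Si](CC)(CC)CC)C[C@@H]12 | intermediate
37 | (1S,2S,3E,6E,8R,11S,12S,13S)-11,12-epoxy-8,13-dihydroxycembra-3,6,15(17)-trien-16,2-olide | C=C1C(=O)O[C@H]2/C=C(\C)C/C=C/[C@](C)(O)CC[C@@H]3O[C@@]3(C)[C@@H](O)C[C@@H]12 | intermediate
38 | (1S,2S,3E,6E,8R,11S,12R,13S)-13-acetoxy-11,12-epoxy-8-hydroxycembra-3,6,15(17)-trien-16,2-olide | C=C1C(=O)O[C@H]2/C=C(\C)C/C=C/[C@](C)(O)CC[C@@H]3O[C@@]3(C)[C@@H](OC(C)=O)C[C@@H]12 | target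

**Totals**

Total step count: 25 (west 1–8, east 9–16, coupling and endgame 17–25).
Longest linear sequence: 17 steps (steps 9–16 then 17–25; the west branch, steps 1–8 then 17–25, is equally long).

**Three steps most likely to fail, with fallbacks**

Step 12 (Fráter–Seebach alkylation with a bromoacetate). The dianion may be alkylated sluggishly, or proton transfer to the α‑bromo ester may compete. The fallback sets out from 16 and returns at 20. It forms the C–C bond first and lets an enzyme set both centres: 16 is alkylated at C2 with 18 (K2CO3, acetone, rt) to give racemic 4-tert-butyl 1-ethyl 2-[(2E)-3-methylhexa-2,5-dienoyl]butanedioate F1. The stereocentre of F1 lies between two carbonyls and epimerises freely at pH 7, so an anti‑selective ketoreductase from the same panel (NADP+, iPrOH, buffer, 30 °C) reduces it by dynamic reductive kinetic resolution to 20.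

Step 17 (Fukuyama coupling). Zinc insertion next to the lactone may be slow, or zerovalent palladium may ionise the allylic lactone C–O bond. The fallback sets out from 26, uses aldehyde 7 (already on the route, so steps 7 and 8 are not needed), and returns at 28. Iodide 26 is added to 7 by a cobalt‑catalysed alkyl Nozaki–Hiyama–Kishi reaction (CrCl2, catalytic cobalt phthalocyanine Co(C32H16N8), DMF, rt). This gives the C13‑epimeric alcohols (4S,5R)-4-[(3E,7R)-2-hydroxy-3,7-dimethyl-7-(triethylsilyloxy)nona-3,8-dien-1-yl]-5-[(1E)-2-methylpenta-1,4-dien-1-yl]oxolan-2-one F2. Dess–Martin periodinane (NaHCO3, CH2Cl2) oxidises both epimers to enone 28, and the CBS step then sets C13 as before.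

Step 21 (ring‑closing metathesis). The vinyl group next to the silyloxy‑bearing quaternary C8 is a poor metathesis partner and oligomers may dominate. The fallback sets out from 29 and returns at 32; it closes the ring earlier, on a substrate with a free tertiary allylic hydroxyl and no epoxide or enone for that hydroxyl to attack. Alcohol 29 is desilylated (HF·pyridine, pyridine, THF) to (4S,5R)-4-[(2S,3E,7R)-2,7-dihydroxy-3,7-dimethylnona-3,8-dien-1-yl]-5-[(1E)-2-methylpenta-1,4-dien-1-yl]oxolan-2-one F3. Hydroxyl‑assisted ring‑closing metathesis (second-generation Grubbs catalyst, toluene, 1 mM, 60 °C) gives (1S,2R,3E,6E,8R,11E,13S)-8,13-dihydroxy-17-norcembra-3,6,11-trien-16,2-olide F4. The matched Sharpless epoxidation of step 19, now on the ring allylic alcohol, gives (1S,2R,3E,6E,8R,11S,12S,13S)-11,12-epoxy-8,13-dihydroxy-17-norcembra-3,6-dien-16,2-olide F5. Bis‑silylation (Et3SiOTf, 2,6-lutidine, CH2Cl2, −78 °C) rejoins the route at 32.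

**Further compounds**

F1 | step 12 | 4-tert-butyl 1-ethyl 2-[(2E)-3-methylhexa-2,5-dienoyl]butanedioate (racemic) | C=CC/C(C)=C/C(=O)C(CC(=O)OC(C)(C)C)C(=O)OCC
F2 | step 17 | (4S,5R)-4-[(3E,7R)-2-hydroxy-3,7-dimethyl-7-(triethylsilyloxy)nona-3,8-dien-1-yl]-5-[(1E)-2-methylpenta-1,4-dien-1-yl]oxolan-2-one (C13 epimer mixture) | C=C[C@](C)(O[Si](CC)(CC)CC)CC/C=C(\C)C(O)C[C@H]1CC(=O)O[C@H]1/C=C(\C)CC=C
F3 | step 21 | (4S,5R)-4-[(2S,3E,7R)-2,7-dihydroxy-3,7-dimethylnona-3,8-dien-1-yl]-5-[(1E)-2-methylpenta-1,4-dien-1-yl]oxolan-2-one | C=C[C@](C)(O)CC/C=C(\C)[C@@H](O)C[C@H]1CC(=O)O[C@H]1/C=C(\C)CC=C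
F4 | step 21 | (1S,2R,3E,6E,8R,11E,13S)-8,13-dihydroxy-17-norcembra-3,6,11-trien-16,2-olide | C1C(=O)O[C@H]2/C=C(\C)C/C=C/[C@](C)(O)CC/C=C(\C)[C@@H](O)C[C@@H]12
F5 | step 21 | (1S,2R,3E,6E,8R,11S,12S,13S)-11,12-epoxy-8,13-dihydroxy-17-norcembra-3,6-dien-16,2-olide | C1C(=O)O[C@H]2/C=C(\C)C/C=C/[C@](C)(O)CC[C@@H]3O[C@@]3(C)[C@@H](O)C[C@@H]12
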